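**Plan**
- Retrosynthesis: the acetonide is removed last; the 1-carboxyvinyl group goes back through CO insertion into an enol triflate to a C2 acetyl and then a C2 ester group; the oxane is then cut in one stroke at ring O1–C6H2 and ring C4H2–C5H.
- Enabling feature: O1–C2–C3–C4 of the oxane, with an acyl carbon on C2, is the s-cis 1-oxadiene O=C–C=C of a vinyl α-keto ester, and C6H2–C5H(side chain) is the carbonyl carbon plus α-carbon of an aldehyde. The ring is therefore the twice-reduced adduct of an enamine/oxadiene [4+2] reaction.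
- The aldehyde comes from an allyl group by hydroformylation; its diol comes from geranyl bromide and methallyl alcohol by asymmetric epoxidation, allylboration and hydride opening.
- Forward: C14 allylic alcohol → epoxide → allyl carbinol → diol acetonide → aldehyde → [4+2] closes the only ring → lactol and enol ether reduced → ester turned into the acrylic acid → diol freed.
- Stereochemistry: tertiary carbinol by Sharpless asymmetric epoxidation; secondary carbinol by reagent-controlled allylboration; ring C5 by the chiral amine catalyst of the key step; ring C2 relayed from C5 by equilibration of the α-alkoxy ester to the 2,5-trans (diequatorial) oxane.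

Key step: step 9

Remark: the target is read as 2R,5S at the oxane (2,5-trans; O1, C2 bears the acrylic acid, C5 the side chain, C6 is OCH2) and 3R,4R in the diol, which is the syn-diol pattern of an (E)-alkene.
Shorthand in names: Diox = (4R,5R)-5-[(3E)-4,8-dimethylnona-3,7-dien-1-yl]-2,2,5-trimethyl-1,3-dioxolan-4-yl.

**Step 1**
Reactants: 1 2-methylprop-2-en-1-ol; 2 geranyl bromide
Product: 4 (5E)-6,10-dimethyl-2-methylideneundeca-5,9-dien-1-ol, via dilithiated methallyl alcohol 3 (not isolated)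
Conditions: n-BuLi (2.2 equiv), TMEDA, Et2O/hexane, 0 °C → rt; then 2, −78 °C → rt
Reagents that add atoms: none
Why: Double deprotonation gives the O,C-dianion, whose allylic carbanion displaces the primary allylic bromide (SN2 alkylation of a methallyl alcohol dianion), attaching the chain with the (E)-alkene intact.

**Step 2**
Reactants: 4 (5E)-6,10-dimethyl-2-methylideneundeca-5,9-dien-1-ol
Product: 5 [(2R)-2-[(3E)-4,8-dimethylnona-3,7-dien-1-yl]oxiran-2-yl]methanol
Conditions: Ti(OiPr)4 (10 mol%), D-(−)-diethyl tartrate (12 mol%), t-BuOOH, 4 Å MS, CH2Cl2, −20 °C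
Reagents that add atoms: tert-butyl hydroperoxide, CC(C)(C)OO
Why: Sharpless asymmetric epoxidation is directed by the allylic hydroxyl, so only the 1,1-disubstituted allylic alkene reacts, and the D-tartrate should deliver oxygen to the face that gives the (R)-epoxide, the future tertiary carbinol centre.

**Step 3**
Reactants: 5 [(2R)-2-[(3E)-4,8-dimethylnona-3,7-dien-1-yl]oxiran-2-yl]methanol
Product: 6 (2S)-2-[(3E)-4,8-dimethylnona-3,7-dien-1-yl]oxirane-2-carbaldehyde
Conditions: Dess–Martin periodinane, NaHCO3, CH2Cl2, 0 °C → rt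
Reagents that add atoms: none
Why: Buffered Dess–Martin oxidation stops at the aldehyde, and the quaternary α-carbon cannot epimerise.

**Step 4**
Reactants: 6 (2S)-2-[(3E)-4,8-dimethylnona-3,7-dien-1-yl]oxirane-2-carbaldehyde
Product: 8 (1R)-1-[(2S)-2-[(3E)-4,8-dimethylnona-3,7-dien-1-yl]oxiran-2-yl]but-3-en-1-ol, via borinate ester 7 (not isolated)
Conditions: B-allyldiisopinocampheylborane derived from (−)-α-pinene (lIpc2B-allyl), Et2O, −78 °C; then HOCH2CH2NH2, rt
Reagents that add atoms: B-allyldiisopinocampheylborane from (−)-α-pinene, C=CCB([C@H]1C[C@H]2C[C@@H]([C@@H]1C)C2(C)C)[C@H]1C[C@H]2C[C@@H]([C@@H]1C)C2(C)C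
Why: Brown asymmetric allylboration through a chair six-membered transition state is reagent-controlled; this enantiomer of the borane should add allyl to the Re face and set the (R) carbinol, and the non-basic work-up avoids Payne rearrangement of the epoxy alcohol.

**Step 5**
Reactants: 8 (1R)-1-[(2S)-2-[(3E)-4,8-dimethylnona-3,7-dien-1-yl]oxiran-2-yl]but-3-en-1-ol
Product: 9 (4R,5R,8E)-5,9,13-trimethyltetradeca-1,8,12-triene-4,5-diol
Conditions: LiAlH4, THF, 0 °C → rt
Reagents that add atoms: none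
Why: Hydride opens the 2,2-disubstituted epoxide at its unhindered CH2 terminus (SN2 epoxide reduction), giving the methyl-bearing tertiary alcohol without touching either stereocentre.

**Step 6**
Reactants: 9 (4R,5R,8E)-5,9,13-trimethyltetradeca-1,8,12-triene-4,5-diol
Product: 10 (4R,5R)-5-[(3E)-4,8-dimethylnona-3,7-dien-1-yl]-2,2,5-trimethyl-4-(prop-2-en-1-yl)-1,3-dioxolane
Conditions: 2,2-dimethoxypropane, PPTS (cat.), CH2Cl2, rt
Reagents that add atoms: 2,2-dimethoxypropane, COC(C)(C)OC
Why: Acid-catalysed transacetalisation gives the isopropylidene acetal of the vicinal diol (acetonide protection), which masks both hydroxyls for the Lewis-acidic, basic and organometallic steps that follow.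

**Step 7**
Reactants: 10 (4R,5R)-5-[(3E)-4,8-dimethylnona-3,7-dien-1-yl]-2,2,5-trimethyl-4-(prop-2-en-1-yl)-1,3-dioxolane
Product: 11 4-Diox-butanal
Conditions: Rh(acac)(CO)2 (1 mol%), Xantphos (4 mol%), CO/H2 (1:1, 10 bar), toluene, 70 °C
Reagents that add atoms: carbon monoxide, [C-]#[O+]
Why: Rhodium-catalysed hydroformylation with a wide-bite-angle diphosphine is linear-selective for the monosubstituted alkene and leaves the trisubstituted alkenes, adding the carbon that becomes the ring OCH2.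

**Step 8**
Reactants: 12 methyl 2-hydroxybut-3-enoate (racemic)
Product: 13 methyl 2-oxobut-3-enoate
Conditions: Dess–Martin periodinane, CH2Cl2, 0 °C → rt; cold filtered solution used at once
Reagents that add atoms: none
Why: Dess–Martin oxidation of the allylic α-hydroxy ester gives the vinyl α-keto ester under neutral, non-nucleophilic conditions; it is used fresh because it dimerises on standing.

**Step 9**
Reactants: 11 4-Diox-butanal; 13 methyl 2-oxobut-3-enoate
Product: 16 methyl (3S)-3-(2-Diox-ethyl)-2-hydroxy-3,4-dihydro-2H-pyran-6-carboxylate (anomeric mixture at C2), via enamine 14 (not isolated), via cyclic N,O-acetal 15 (not isolated)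
Conditions: (R)-2-[diphenyl(trimethylsilyloxy)methyl]pyrrolidine (15 mol%), silica gel, CH2Cl2, −20 °C → rt, slow addition of 13; aqueous work-up
Reagents that add atoms: none
Why: Aldehyde 11 condenses with the chiral pyrrolidine to the (E)-enamine 14, whose nucleophilic β-carbon bonds to the terminal CH2 of the s-cis oxadiene C=C–C=O of 13 while the keto oxygen bonds to the former aldehyde carbon (asynchronous [4+2], or Michael addition then O-attack on the iminium ion), giving N,O-acetal 15, which silica gel and water hydrolyse to lactol 16 with release of the catalyst. The closest known reaction type is the amine-catalysed inverse-electron-demand oxa-Diels–Alder reaction of enolisable aldehydes with β,γ-unsaturated α-keto esters. The dihydropyran ring closes as a [4+2] cycloaddition, the second bond being a 6-exo-trig attack of the enolate oxygen on the exocyclic C=N+ carbon. The new C3 centre (ring C5 of the target) is set by the catalyst: the diphenyl(silyloxy)methyl group shields one face of the s-trans enamine, so 13 approaches the other face and the (R)-catalyst should give the (S) centre, while the hemiacetal carbon forms as an anomeric mixture that step 10 removes. The step needs chemoselectivity for the cross reaction over dimerisation of 13 and self-aldolisation of 11, secured by the polarity match of enamine carbon and ester-activated vinyl terminus, by slow addition of cold 13 and by the product resting as a lactol; it also needs catalyst control over the acetonide centres, which sit four atoms from the reacting carbon and should not bias the face.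

**Step 10**
Reactants: 16 methyl (3S)-3-(2-Diox-ethyl)-2-hydroxy-3,4-dihydro-2H-pyran-6-carboxylate
Product: 17 methyl (3S)-3-(2-Diox-ethyl)-3,4-dihydro-2H-pyran-6-carboxylate
Conditions: Et3SiH, BF3·OEt2, CH2Cl2, −78 → −30 °C
Reagents that add atoms: none
Why: The Lewis acid ionises the hemiacetal to the cyclic oxocarbenium ion, which triethylsilane reduces (ionic hydrogenation of a lactol), leaving the ring OCH2; low temperature should spare acetonide and alkenes.

**Step 11**
Reactants: 17 methyl (3S)-3-(2-Diox-ethyl)-3,4-dihydro-2H-pyran-6-carboxylate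
Product: 19 methyl (2R,5S)-5-(2-Diox-ethyl)oxane-2-carboxylate, via cis ester 18 (not isolated)
Conditions: Cu(OAc)2·H2O (cat.), 1,2-bis(diphenylphosphino)benzene (cat.), (EtO)2MeSiH, t-BuOH, toluene, rt; then NaOMe, MeOH, 40 °C
Reagents that add atoms: none
Why: Copper hydride adds to the β-carbon of the α-alkoxy acrylate (conjugate reduction) without touching isolated alkenes, and methoxide then epimerises the α-alkoxy ester through its enolate to the more stable 2,5-trans diequatorial oxane, so C2 is relayed from C5 under thermodynamic control.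

**Step 12**
Reactants: 19 methyl (2R,5S)-5-(2-Diox-ethyl)oxane-2-carboxylate
Product: 20 (2R,5S)-5-(2-Diox-ethyl)-N-methoxy-N-methyloxane-2-carboxamide
Conditions: MeNH(OMe)·HCl, i-PrMgCl, THF, −20 → 0 °C
Reagents that add atoms: N,O-dimethylhydroxylamine hydrochloride, CNOC.Cl
Why: The chloromagnesium amide of N,O-dimethylhydroxylamine converts the ester into the Weinreb amide (aminolysis), and any C2 epimerisation returns to the favoured trans isomer.

**Step 13**
Reactants: 20 (2R,5S)-5-(2-Diox-ethyl)-N-methoxy-N-methyloxane-2-carboxamide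
Product: 21 1-[(2R,5S)-5-(2-Diox-ethyl)oxan-2-yl]ethan-1-one
Conditions: MeMgBr, THF, −78 → 0 °C
Reagents that add atoms: methylmagnesium bromide, C[Mg]Br
Why: The chelated tetrahedral intermediate of the Weinreb amide stops the addition at the methyl ketone (Weinreb ketone synthesis).

**Step 14**
Reactants: 21 1-[(2R,5S)-5-(2-Diox-ethyl)oxan-2-yl]ethan-1-one
Product: 23 1-[(2R,5R)-5-(2-Diox-ethyl)oxan-2-yl]ethenyl trifluoromethanesulfonate, via potassium enolate 22 (not isolated)
Conditions: KN(SiMe3)2, THF, −78 °C; then PhNTf2, −78 → 0 °C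
Reagents that add atoms: N-phenylbis(trifluoromethanesulfonimide), FC(F)(F)S(=O)(=O)N(c1ccccc1)S(=O)(=O)C(F)(F)F
Why: Kinetic deprotonation by the hindered amide base occurs at the methyl group, and O-triflation of the enolate gives the terminal enol triflate (enol triflate formation).

**Step 15**
Reactants: 23 1-[(2R,5R)-5-(2-Diox-ethyl)oxan-2-yl]ethenyl trifluoromethanesulfonate
Product: 24 2-[(2R,5R)-5-(2-Diox-ethyl)oxan-2-yl]prop-2-enoic acid
Conditions: Pd(OAc)2 (5 mol%), dppf (10 mol%), KOAc, CO (1 atm), DMF/H2O, 50 °C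
Reagents that add atoms: carbon monoxide, [C-]#[O+]; water, O
Why: Oxidative addition of the enol triflate to zerovalent palladium, CO insertion and capture of the acylpalladium species by water give the α-substituted acrylic acid (palladium-catalysed hydroxycarbonylation).

**Step 16**
Reactants: 24 2-[(2R,5R)-5-(2-Diox-ethyl)oxan-2-yl]prop-2-enoic acid
Product: 25 2-[(2R,5S)-5-[(3R,4R,7E)-3,4-dihydroxy-4,8,12-trimethyltrideca-7,11-dien-1-yl]oxan-2-yl]prop-2-enoic acid
Conditions: AcOH/H2O (4:1), 40 °C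
Reagents that add atoms: none
Why: Mild aqueous acid hydrolyses the isopropylidene acetal (acetonide cleavage) and should not dehydrate the tertiary alcohol or cyclise the diene.

**Compound list**
1 | 2-methylprop-2-en-1-ol | CC(=C)CO | starting material
2 | geranyl bromide, (2E)-1-bromo-3,7-dimethylocta-2,6-diene | BrC/C=C(\C)CCC=C(C)C | starting material
3 | dilithiated methallyl alcohol | [Li]CC(=C)CO[Li] | intermediate (not isolated)
4 | (5E)-6,10-dimethyl-2-methylideneundeca-5,9-dien-1-ol | OCC(=C)CC/C=C(\C)CCC=C(C)C | intermediate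
5 | [(2R)-2-[(3E)-4,8-dimethylnona-3,7-dien-1-yl]oxiran-2-yl]methanol | OC[C@@]1(CO1)CC/C=C(\C)CCC=C(C)C | intermediate
6 | (2S)-2-[(3E)-4,8-dimethylnona-3,7-dien-1-yl]oxirane-2-carbaldehyde | O=C[C@@]1(CO1)CC/C=C(\C)CCC=C(C)C | intermediate
7 | (1R)-1-[(2S)-2-[(3E)-4,8-dimethylnona-3,7-dien-1-yl]oxiran-2-yl]but-3-en-1-yl diisopinocampheylborinate | C=CC[C@@H](OB([C@H]1C[C@H]2C[C@@H]([C@@H]1C)C2(C)C)[C@H]1C[C@H]2C[C@@H]([C@@H]1C)C2(C)C)[C@@]1(CO1)CC/C=C(\C)CCC=C(C)C | intermediate (not isolated)
8 | (1R)-1-[(2S)-2-[(3E)-4,8-dimethylnona-3,7-dien-1-yl]oxiran-2-yl]but-3-en-1-ol | C=CC[C@@H](O)[C@@]1(CO1)CC/C=C(\C)CCC=C(C)C | intermediate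
9 | (4R,5R,8E)-5,9,13-trimethyltetradeca-1,8,12-triene-4,5-diol | C=CC[C@@H](O)[C@](C)(O)CC/C=C(\C)CCC=C(C)C | intermediate
10 | (4R,5R)-5-[(3E)-4,8-dimethylnona-3,7-dien-1-yl]-2,2,5-trimethyl-4-(prop-2-en-1-yl)-1,3-dioxolane | C=CC[C@H]1OC(C)(C)O[C@]1(C)CC/C=C(\C)CCC=C(C)C | intermediate
11 | 4-[(4R,5R)-5-[(3E)-4,8-dimethylnona-3,7-dien-1-yl]-2,2,5-trimethyl-1,3-dioxolan-4-yl]butanal | O=CCCC[C@H]1OC(C)(C)O[C@]1(C)CC/C=C(\C)CCC=C(C)C | intermediate
12 | methyl 2-hydroxybut-3-enoate (racemic) | COC(=O)C(O)C=C | starting material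
13 | methyl 2-oxobut-3-enoate | COC(=O)C(=O)C=C | intermediate
14 | (E)-enamine of 11 with (R)-2-[diphenyl(trimethylsilyloxy)methyl]pyrrolidine | C[Si](C)(C)OC(c1ccccc1)(c1ccccc1)[C@H]1CCCN1/C=C/CC[C@H]2OC(C)(C)O[C@]2(C)CC/C=C(\C)CCC=C(C)C | intermediate (not isolated)
15 | methyl (3S)-3-(2-Diox-ethyl)-2-[(2R)-2-[diphenyl(trimethylsilyloxy)methyl]pyrrolidin-1-yl]-3,4-dihydro-2H-pyran-6-carboxylate | COC(=O)C1=CC[C@H](CC[C@H]2OC(C)(C)O[C@]2(C)CC/C=C(\C)CCC=C(C)C)C(O1)N1CCC[C@@H]1C(c1ccccc1)(c1ccccc1)O[Si](C)(C)C | intermediate (not isolated)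
16 | methyl (3S)-3-(2-Diox-ethyl)-2-hydroxy-3,4-dihydro-2H-pyran-6-carboxylate (anomeric mixture) | COC(=O)C1=CC[C@H](CC[C@H]2OC(C)(C)O[C@]2(C)CC/C=C(\C)CCC=C(C)C)C(O)O1 | intermediate
17 | methyl (3S)-3-(2-Diox-ethyl)-3,4-dihydro-2H-pyran-6-carboxylate | COC(=O)C1=CC[C@H](CC[C@H]2OC(C)(C)O[C@]2(C)CC/C=C(\C)CCC=C(C)C)CO1 | intermediate
18 | methyl (2S,5S)-5-(2-Diox-ethyl)oxane-2-carboxylate (cis) | COC(=O)[C@@H]1CC[C@H](CC[C@H]2OC(C)(C)O[C@]2(C)CC/C=C(\C)CCC=C(C)C)CO1 | intermediate (not isolated)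
19 | methyl (2R,5S)-5-(2-Diox-ethyl)oxane-2-carboxylate (trans) | COC(=O)[C@H]1CC[C@H](CC[C@H]2OC(C)(C)O[C@]2(C)CC/C=C(\C)CCC=C(C)C)CO1 | intermediate
20 | (2R,5S)-5-(2-Diox-ethyl)-N-methoxy-N-methyloxane-2-carboxamide | CON(C)C(=O)[C@H]1CC[C@H](CC[C@H]2OC(C)(C)O[C@]2(C)CC/C=C(\C)CCC=C(C)C)CO1 | intermediate
21 | 1-[(2R,5S)-5-(2-Diox-ethyl)oxan-2-yl]ethan-1-one | CC(=O)[C@H]1CC[C@H](CC[C@H]2OC(C)(C)O[C@]2(C)CC/C=C(\C)CCC=C(C)C)CO1 | intermediate
22 | potassium enolate of 21 (methyl side) | [K+].[O-]C(=C)[C@H]1CC[C@H](CC[C@H]2OC(C)(C)O[C@]2(C)CC/C=C(\C)CCC=C(C)C)CO1 | intermediate (not isolated)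
23 | 1-[(2R,5R)-5-(2-Diox-ethyl)oxan-2-yl]ethenyl trifluoromethanesulfonate | C=C(OS(=O)(=O)C(F)(F)F)[C@H]1CC[C@H](CC[C@H]2OC(C)(C)O[C@]2(C)CC/C=C(\C)CCC=C(C)C)CO1 | intermediate
24 | 2-[(2R,5R)-5-(2-Diox-ethyl)oxan-2-yl]prop-2-enoic acid | C=C(C(=O)O)[C@H]1CC[C@H](CC[C@H]2OC(C)(C)O[C@]2(C)CC/C=C(\C)CCC=C(C)C)CO1 | intermediate
25 | 2-[(2R,5S)-5-[(3R,4R,7E)-3,4-dihydroxy-4,8,12-trimethyltrideca-7,11-dien-1-yl]oxan-2-yl]prop-2-enoic acid | C=C(C(=O)O)[C@H]1CC[C@H](CC[C@@H](O)[C@](C)(O)CC/C=C(\C)CCC=C(C)C)CO1 | target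

**Count**
Total steps: 16. Longest linear sequence: 15 (steps 1–7 and 9–16; step 8 is a one-step branch).

**Steps most likely to fail**

Step 9. The γ-unsubstituted keto ester 13 may dimerise, polymerise or add to the amine catalyst faster than it meets the enamine, and facial selectivity may erode. The fallback sets out from 11 and returns at 21; it forms the two ring bonds in separate operations with a bench-stable vinyl ketone. Commercial ethyl (S)-2-[(tert-butyldimethylsilyl)oxy]propanoate is converted with MeNH(OMe)·HCl/i-PrMgCl into (2S)-2-[(tert-butyldimethylsilyl)oxy]-N-methoxy-N-methylpropanamide F1, and vinylmagnesium bromide gives (4S)-4-[(tert-butyldimethylsilyl)oxy]pent-1-en-3-one F2. Amine-catalysed Michael addition of 11 to F2 (same (R)-prolinol silyl ether, catechol co-catalyst) should give (2S,6S)-6-[(tert-butyldimethylsilyl)oxy]-2-(2-Diox-ethyl)-5-oxoheptanal F3. NaBH(OAc)3 should reduce only the aldehyde, giving (2S,6S)-2-[(tert-butyldimethylsilyl)oxy]-6-(hydroxymethyl)-8-Diox-octan-3-one F4. Reductive etherification (Et3SiH, TMSOTf, −78 °C; axial hydride delivery to the cyclic oxocarbenium ion) should give the 2,5-trans oxane tert-butyl{(1S)-1-[(2R,5R)-5-(2-Diox-ethyl)oxan-2-yl]ethoxy}dimethylsilane F5. TBAF gives (1S)-1-[(2R,5R)-5-(2-Diox-ethyl)oxan-2-yl]ethan-1-ol F6, and Dess–Martin oxidation gives 21.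

Step 10. Ionisation of the lactol is slowed by the ester on the enol ether; the oxocarbenium ion may lose the C3 proton to give an achiral 4H-pyran, or the Lewis acid may open the acetonide. The fallback sets out from 16 and returns at 19. NaBH4 in MeOH reduces the open keto aldehyde tautomer to methyl (5R)-2-hydroxy-5-(hydroxymethyl)-7-Diox-heptanoate F7 (C2 epimers). Selective tosylation of the primary alcohol (TsCl, pyridine, 0 °C) gives methyl (5R)-2-hydroxy-5-{[(4-methylbenzenesulfonyl)oxy]methyl}-7-Diox-heptanoate F8. NaH in THF closes the oxane by intramolecular Williamson etherification (6-exo-tet) to the 18/19 mixture, which NaOMe/MeOH equilibrates to 19.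

Step 11. Copper hydride may be too slow on the donor-substituted acrylate, or the equilibration may leave too much cis ester. The fallback sets out from 17 and returns at 19. LiOH hydrolysis gives (3S)-3-(2-Diox-ethyl)-3,4-dihydro-2H-pyran-6-carboxylic acid F9. Carboxylate-directed homogeneous hydrogenation (H2, Ru(OAc)2(BINAP), MeOH), which leaves isolated trisubstituted alkenes and whose ligand enantiomer can be chosen to favour the 2R acid, gives (5S)-5-(2-Diox-ethyl)oxane-2-carboxylic acid F10. TMSCHN2 returns the 18/19 esters for the same NaOMe equilibration to 19.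

**Further compounds**
F1 | step 9 | (2S)-2-[(tert-butyldimethylsilyl)oxy]-N-methoxy-N-methylpropanamide | CON(C)C(=O)[C@H](C)O[Si](C)(C)C(C)(C)C
F2 | step 9 | (4S)-4-[(tert-butyldimethylsilyl)oxy]pent-1-en-3-one | C=CC(=O)[C@H](C)O[Si](C)(C)C(C)(C)C
F3 | step 9 | (2S,6S)-6-[(tert-butyldimethylsilyl)oxy]-2-(2-Diox-ethyl)-5-oxoheptanal | O=C[C@H](CCC(=O)[C@H](C)O[Si](C)(C)C(C)(C)C)CC[C@H]1OC(C)(C)O[C@]1(C)CC/C=C(\C)CCC=C(C)C
F4 | step 9 | (2S,6S)-2-[(tert-butyldimethylsilyl)oxy]-6-(hydroxymethyl)-8-Diox-octan-3-one | OC[C@H](CCC(=O)[C@H](C)O[Si](C)(C)C(C)(C)C)CC[C@H]1OC(C)(C)O[C@]1(C)CC/C=C(\C)CCC=C(C)C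
F5 | step 9 | tert-butyl{(1S)-1-[(2R,5R)-5-(2-Diox-ethyl)oxan-2-yl]ethoxy}dimethylsilane | C[C@H](O[Si](C)(C)C(C)(C)C)[C@H]1CC[C@H](CC[C@H]2OC(C)(C)O[C@]2(C)CC/C=C(\C)CCC=C(C)C)CO1
F6 | step 9 | (1S)-1-[(2R,5R)-5-(2-Diox-ethyl)oxan-2-yl]ethan-1-ol | C[C@H](O)[C@H]1CC[C@H](CC[C@H]2OC(C)(C)O[C@]2(C)CC/C=C(\C)CCC=C(C)C)CO1
F7 | step 10 | methyl (5R)-2-hydroxy-5-(hydroxymethyl)-7-Diox-heptanoate (C2 epimers) | COC(=O)C(O)CC[C@@H](CO)CC[C@H]1OC(C)(C)O[C@]1(C)CC/C=C(\C)CCC=C(C)C
F8 | step 10 | methyl (5R)-2-hydroxy-5-{[(4-methylbenzenesulfonyl)oxy]methyl}-7-Diox-heptanoate (C2 epimers) | COC(=O)C(O)CC[C@@H](COS(=O)(=O)c1ccc(C)cc1)CC[C@H]1OC(C)(C)O[C@]1(C)CC/C=C(\C)CCC=C(C)C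
F9 | step 11 | (3S)-3-(2-Diox-ethyl)-3,4-dihydro-2H-pyran-6-carboxylic acid | OC(=O)C1=CC[C@H](CC[C@H]2OC(C)(C)O[C@]2(C)CC/C=C(\C)CCC=C(C)C)CO1
F10 | step 11 | (5S)-5-(2-Diox-ethyl)oxane-2-carboxylic acid (C2 epimers) | OC(=O)C1CC[C@H](CC[C@H]2OC(C)(C)O[C@]2(C)CC/C=C(\C)CCC=C(C)C)CO1
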